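## The problem

The target is a 1-aryl-1,2-dihydronaphthalene. Ring B (C1, C2, C3, C4, C4a, C8a) is fused to the trioxygenated ring A, carries ring C on C1 and 4-hydroxybenzoyl groups on C2 and C3 (carbonyl carbons C9 and C10), and holds a C3=C4 double bond conjugated with ring A and the C10 ketone. The only stereocentres are the neighbours C1 and C2, both S, with the C1 aryl and the C2 aroyl cis. C1 is a doubly benzylic methine and configurationally robust, but it cannot steer C2 by equilibration: C2–H is α to the C9 ketone and allylic to C3=C4, and equilibration is expected to move the aroyl group to the trans side or shift the double bond to C2=C3, one dehydrogenation away from a flat 1-arylnaphthalene. C2 therefore has to be set kinetically, together with C1, and must afterwards be spared strong base and long contact with acid. Six phenols (a catechol unit on each of rings A and C, two para-hydroxyaryl ketones) are oxidation-prone and should travel under one masking group that is removed without base, while the methyl ethers at C8 and C2' stay. Rings A and C share the same 2-methoxy-3,4-dioxygenated pattern counted from C1; ring A only carries C4 in addition, ortho to C1, so both can come from one building block. The enabling feature lies in ring B: C1–C2 and C3–C4 flank C2–C3, so cutting them leaves a diene C1=C8a–C4a=C4 (an ortho-quinodimethane of ring A) and a two-carbon unit C2=C3 with the same aroyl group at both ends; since C3=C4 can descend from a C4 carbinol β to the C10 ketone, the diene can be the photoenol of an ortho-benzylbenzaldehyde whose C1–H bonds are doubly benzylic.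

## Retrosynthesis

**21 to 20.** The six phenolic O–H bonds of the target 21 are traced back to methoxymethyl ethers in 20. This acetal withstands organozinc reagents, peracid, a titanium alkoxide and amine bases, and it leaves under acid, the only medium in which C2 is not at immediate risk. The forward step is a mild acetal methanolysis that leaves two aryl methyl ethers, two ketones and the C3=C4 bond alone.

**20 to 18.** Formal hydration of C3=C4 with oxygen on C4 leads to the benzylic β-hydroxy ketone 18. Placing the oxygen on C4 rather than carrying the alkene through the ring-forming step keeps C4 at the aldehyde oxidation level in the next disconnection. The forward elimination can only run toward C3, because C4a bears no hydrogen, and in the all-cis isomer H3 is anti to the C4 oxygen. The two extra stereocentres of 18 (C3, C4) are disposable.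

**18 to 12 and 16.** C1–C2 and C3–C4 are cut together. Neighbouring cuts (C4–C4a by arene alkylation, C1–C2 alone by conjugate addition) close ring B stepwise and leave the C1/C2 relationship to equilibration. The double cut makes it a consequence of geometry in a concerted cycloaddition. The precursors are the flat ortho-benzylbenzaldehyde 12 and the symmetrical Z-enedione 16, joined through the photoenol 17. The forward reaction must deliver the dienol with hydroxyl and aryl outside, keep the dienophile Z, add endo, and choose one diene face. A titanium alkoxide that binds the dienol oxygen and the C10 carbonyl, carrying a TADDOL-type ligand, answers the last two demands. The Z geometry is indispensable: an E-enedione bound through the same chelate would place the C2 aroyl trans to the C1 aryl.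

**12 to 10 and 6.** The C8a–C1 bond (aryl–CH2) is cut to aryl triflate 10 and benzylic chloride 6, joined by way of benzylzinc reagent 11. Direct ortho-metalation of a ring A benzaldehyde surrogate was set aside, because the position next to a methoxymethyl ether (C5) would be metalated in competition with the one next to the methyl ether (C8a). A triflate fixes the coupling site by the position of an oxygen atom. The forward coupling must tolerate a free formyl group and an electrophile substituted on both ortho positions.

**10 to 9, 8 and 3; 6 to 4 and 3.** The triflate oxygen of 10 is a phenol in salicylaldehyde 9, whose formyl group (C4) is removed to give phenol 8. In 8 the hydroxyl has exactly one free ortho position and a blocked para position, so ortho-formylation is regiochemically unambiguous. Phenol 8 arises from aldehyde 3 by exchange of the formyl group for hydroxyl (Baeyer–Villiger). Chloride 6 comes from the same aldehyde 3 through alcohol 4. Rings A and C thus diverge from one compound, which reflects their common substitution pattern.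

**3 to 2 and 1.** Aldehyde 3 is reached from 2,3,4-trihydroxybenzaldehyde 1 by etherification of O3 and O4 (giving 2) and methylation of the remaining chelated O2. The hydrogen bond of the 2-hydroxyl to the formyl group supplies the selectivity.

**16 to 15, 13 and 14.** The Z-enedione 16 is the ring-opened form of 2,5-diarylfuran 15: the furan ring holds C2 and C3 cis, so oxidative opening gives the Z isomer directly. Dehydrogenation of a saturated 1,4-diketone would give the E isomer and require a separate photoisomerisation. Furan 15 is cut at both aryl–furyl bonds to 2,5-dibromofuran 13 and boronic acid 14.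

## Roads not taken

**Alternative 1:** The cut runs through ring A at C4a–C8a, C5–C6 and C7–C8. Rings A and B would both form in one cobalt-mediated [2+2+2] cyclotrimerisation of enediyne A1 with the diborylalkyne A2, giving the 6,7-diboryl dihydronaphthalene A3. In A1 an ethynyl group on C4 supplies C4a and C5 and a methoxyethynyl group on C1 supplies C8a and C8; A2 supplies C6 and C7. Oxidation of both C–B bonds and unmasking would finish.
- Merits: three C–C bonds and two rings in one step. The oxygen pattern of ring A is written by the tether and the alkyne partner, so no aromatic regiochemistry has to be solved. Here this road is better than the chosen plan, which spends steps 5 to 8 on placing two carbon substituents ortho to each other on ring A.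
- Weak points: the cyclotrimerisation creates no stereocentre, so A1 must already hold C1 and C2 in the correct sense in an open chain. There C2–H is α to a ketone and C1–H is both benzylic and propargylic, open to alkyne–allene isomerisation. A1 also combines an ynol ether, a conjugated enyne and two ketones, and has to be paired with a bulky external alkyne used in excess. Finally, two hindered neighbouring C–B bonds must be oxidised with basic peroxide in the presence of the enone and the base-labile C2.
- Comparison: the chosen plan sets against the higher bond count that the step closing ring B also creates C1 and C2, from flat and robust partners, with every phenolic oxygen in place from the start.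

**Alternative 2:** The cut is C4–C4a. In enaminone A4, C1 carries two identical 2-methoxy-3,4-bis(methoxymethoxy)phenyl groups and C2 two aroyl groups, so no stereocentre is present. A chiral phosphoric acid would activate the aminomethylene ketone and guide one of the two enantiotopic aryl groups onto C4 with loss of the amine, giving A5 with C1 set. One aroyl group would then be cleaved from C2.
- Merits: the hidden symmetry of rings A and C is used most directly, and chirality comes from a catalyst rather than from stoichiometric titanium and ligand. The dihydronaphthalene oxidation level is reached at once, with no carbinol to eliminate. In these respects it is better than the chosen plan.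
- Weak points: the attacking carbon (the future C4a) is para only to the central, twisted oxygen of the aryl group and meta to the outer one, so it is a poor nucleophile for a weakly electrophilic enaminone. The quaternary C2 beside a bis-aryl methine is very congested. Decisively, C2 would become a stereocentre last, by retro-Claisen deacylation and protonation of an enolate under base, which is thermodynamic control at the very centre expected to prefer trans. A choice among three aroyl groups also has to be made.
- Comparison: the chosen plan sets against the catalytic economy a C2 configuration fixed kinetically by suprafacial addition and never exposed to enolate chemistry.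

**Alternative 3:** The cut is C1–C2. Racemic carbinol A6 has a free ring C 4-hydroxyl, and its ring A carries at C4a the chain C4=C3(aroyl)–C2H2–C9 ketone. Under a chiral phosphoric acid it would ionise to a para-quinone methide across C1 and ring C, and the enol of the C9 ketone would add through C2 in a 6-exo closure to give A7, the target as its pentakis(methoxymethyl) ether.
- Merits: enantioconvergent and catalytic; both stereocentres arise in the ring-forming step; the correct oxidation level is reached directly. After the key step it is shorter than the chosen plan and needs neither light nor stoichiometric titanium. In these respects it is better.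
- Weak points: the closure is stepwise and ionic, so the cis relationship must be imposed by the catalyst against the expected steric preference. A7 is a para-hydroxybenzyl ketone that can re-ionise under the same acid, which erodes C1 and C2 toward trans. A6 requires one phenol out of six to be differentiated. Its carbinol oxygen can add to the neighbouring enone (oxa-Michael closure to a dihydroisobenzofuran) in competition with the desired carbon nucleophile.
- Comparison: the chosen plan sets against the shorter endgame a concerted cycloaddition that takes the cis relationship from the Z dienophile and the outside aryl group, needs no differentiated phenol, and draws both aromatic halves from one aldehyde.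

Key step: step 11

Assumption on the chemistry: the TADDOL ligand is taken in the antipode that exposes the diene face leading to the (1S,2S,3S,4S) adduct. Atom numbers follow the target (C9 and C10 are the carbonyl carbons on C2 and C3; primed numbers refer to ring C). Compounds 13 and 14 are taken as catalogue compounds.

## Route

Step 1
Reactants: 1 2,3,4-trihydroxybenzaldehyde
Product: 2 2-hydroxy-3,4-bis(methoxymethoxy)benzaldehyde
Conditions: MOMCl (2.2 equiv), i-Pr2NEt, CH2Cl2, 0 °C → rt
Reagents that add atoms: chloromethyl methyl ether (MOMCl), COCCl
Why: Williamson-type O-alkylation; the 2-hydroxyl is held in a hydrogen bond to the formyl oxygen and is the least nucleophilic, so two equivalents of the chloride should go to O4 and O3, as is usual for polyhydroxybenzaldehydes with a chelated ortho-hydroxyl.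

Step 2
Reactants: 2 2-hydroxy-3,4-bis(methoxymethoxy)benzaldehyde
Product: 3 2-methoxy-3,4-bis(methoxymethoxy)benzaldehyde
Conditions: MeI, K2CO3, DMF, rt
Reagents that add atoms: iodomethane, CI
Why: Williamson ether synthesis on the one remaining phenol; carbonate in DMF breaks the chelate and no other nucleophilic site is left.

Step 3
Reactants: 3 2-methoxy-3,4-bis(methoxymethoxy)benzaldehyde
Product: 4 [2-methoxy-3,4-bis(methoxymethoxy)phenyl]methanol
Conditions: NaBH4, MeOH/THF, 0 °C
Reagents that add atoms: none
Why: Borohydride reduction of an aryl aldehyde; the acetal ethers are inert to hydride and to the basic medium.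

Step 4
Reactants: 4 [2-methoxy-3,4-bis(methoxymethoxy)phenyl]methanol
Product: 6 1-(chloromethyl)-2-methoxy-3,4-bis(methoxymethoxy)benzene, via benzylic mesylate 5 (not isolated)
Conditions: MsCl, Et3N, CH2Cl2, 0 °C → rt
Reagents that add atoms: methanesulfonyl chloride, CS(=O)(=O)Cl
Why: Sulfonylation of a para-alkoxybenzylic alcohol followed by displacement of the mesylate by the chloride ion released in the same flask; the amine-buffered medium spares the acetals and the chloride is used without storage.

Step 5
Reactants: 3 2-methoxy-3,4-bis(methoxymethoxy)benzaldehyde
Product: 8 2-methoxy-3,4-bis(methoxymethoxy)phenol, via aryl formate 7 (not isolated)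
Conditions: mCPBA, CH2Cl2, 0 °C → rt; then K2CO3 (cat.), MeOH, rt
Reagents that add atoms: meta-chloroperoxybenzoic acid, OOC(=O)c1cccc(Cl)c1
Why: Baeyer–Villiger oxidation; in benzaldehydes with ortho and para alkoxy groups the electron-rich aryl group migrates in preference to hydride, and the resulting formate is cleaved by mild methanolysis.

Step 6
Reactants: 8 2-methoxy-3,4-bis(methoxymethoxy)phenol
Product: 9 2-hydroxy-3-methoxy-4,5-bis(methoxymethoxy)benzaldehyde
Conditions: MgCl2, Et3N, (CH2O)n, MeCN, reflux
Reagents that add atoms: paraformaldehyde (as formaldehyde), C=O
Why: Magnesium-mediated ortho-formylation of a phenol; the magnesium phenoxide delivers formaldehyde only to an ortho carbon and a second formaldehyde accepts hydride from the benzylic alkoxide. The other ortho position and the para position of 8 are substituted, so the formyl group can only enter at the carbon that becomes C4a.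

Step 7
Reactants: 9 2-hydroxy-3-methoxy-4,5-bis(methoxymethoxy)benzaldehyde
Product: 10 6-formyl-2-methoxy-3,4-bis(methoxymethoxy)phenyl trifluoromethanesulfonate
Conditions: Tf2O, pyridine, CH2Cl2, 0 °C
Reagents that add atoms: trifluoromethanesulfonic anhydride, O=S(=O)(OS(=O)(=O)C(F)(F)F)C(F)(F)F
Why: O-Sulfonylation of a salicylaldehyde-type phenol under pyridine buffering; it turns the C8a oxygen into a leaving group whose oxidative addition is helped by the ortho formyl group.

Step 8
Reactants: 6 1-(chloromethyl)-2-methoxy-3,4-bis(methoxymethoxy)benzene; 10 6-formyl-2-methoxy-3,4-bis(methoxymethoxy)phenyl trifluoromethanesulfonate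
Product: 12 3-methoxy-2-{[2-methoxy-3,4-bis(methoxymethoxy)phenyl]methyl}-4,5-bis(methoxymethoxy)benzaldehyde, via benzylzinc chloride 11 (not isolated)
Conditions: Zn dust, LiCl, THF, rt; then 10, Pd(OAc)2 (cat.), SPhos (cat.), THF, rt → 40 °C
Reagents that add atoms: none
Why: Negishi coupling between a benzylic zinc reagent and an aryl triflate; LiCl-assisted zinc insertion into alkoxy-substituted benzylic chlorides is established, and Pd(OAc)2 with SPhos couples electrophiles substituted on both ortho positions, the zerovalent palladium inserting at the activated C–O bond. Organozinc reagents tolerate a free aldehyde on the time scale of the coupling, and the C8a–C1 bond can only form where the triflate sits.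

Step 9
Reactants: 13 2,5-dibromofuran; 14 [4-(methoxymethoxy)phenyl]boronic acid
Product: 15 2,5-bis[4-(methoxymethoxy)phenyl]furan
Conditions: Pd(PPh3)4 (cat.), Na2CO3, DME/H2O, 80 °C; 14 (2.2 equiv)
Reagents that add atoms: none
Why: Twofold Suzuki–Miyaura coupling; 2-bromofurans add readily to zerovalent palladium and 2,5-diarylfurans are routinely assembled this way.

Step 10
Reactants: 15 2,5-bis[4-(methoxymethoxy)phenyl]furan
Product: 16 (2Z)-1,4-bis[4-(methoxymethoxy)phenyl]but-2-ene-1,4-dione
Conditions: mCPBA (1.1 equiv), CH2Cl2, 0 °C, dark; aq. NaHCO3 work-up
Reagents that add atoms: meta-chloroperoxybenzoic acid, OOC(=O)c1cccc(Cl)c1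
Why: Oxidative ring opening of a 2,5-disubstituted furan; epoxidation of one furan double bond and opening of the ring gives the 1,4-enedione with the Z geometry imposed by the five-membered ring. Work-up with bicarbonate and exclusion of light and acid should preserve that geometry.

Step 11
Reactants: 12 3-methoxy-2-{[2-methoxy-3,4-bis(methoxymethoxy)phenyl]methyl}-4,5-bis(methoxymethoxy)benzaldehyde; 16 (2Z)-1,4-bis[4-(methoxymethoxy)phenyl]but-2-ene-1,4-dione
Product: 18 [(1S,2S,3S,4S)-4-hydroxy-8-methoxy-1-[2-methoxy-3,4-bis(methoxymethoxy)phenyl]-6,7-bis(methoxymethoxy)-1,2,3,4-tetrahydronaphthalene-2,3-diyl]bis{[4-(methoxymethoxy)phenyl]methanone} (all-cis), via hydroxy-ortho-quinodimethane 17 (not isolated)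
Conditions: 365 nm LED, Ti(Oi-Pr)4 (2 equiv), TADDOL (2 equiv, the enantiomer that gives the 1S,2S,3S,4S adduct), toluene, rt, argon; 16 in excess
Reagents that add atoms: none
Why: Light of 365 nm excites the n,π* state of the aldehyde of 12; after intersystem crossing the carbonyl oxygen takes a hydrogen atom from the doubly benzylic C1 methylene through a six-membered transition state, and the 1,4-biradical relaxes to dienol 17, whose hydroxyl-inside isomer returns to 12 by a thermal 1,5-shift while the hydroxyl-outside isomer lives long enough to be held as a titanium dienolate. The closest known reaction type is the Ti(Oi-Pr)4-mediated photoenolization/Diels–Alder reaction of ortho-alkylbenzaldehydes with enones, known in enantioselective form with TADDOL-type ligands, and thermally generated α-aryl-α'-hydroxy-ortho-quinodimethanes are known to add cis-dienophiles to give all-cis 1-aryl-4-hydroxytetralins. Ring B closes by a single intermolecular, concerted, suprafacial [4+2] cycloaddition in which C1–C2 and C3–C4 form together. C1 and C4 become cis because aryl and hydroxyl both sit outside on the diene termini (an outside aryl avoids the clash with the inner C4 hydrogen at the price of a contact with the C8 methoxy group that ring C can relieve by twisting); C2 and C3 become cis because the Z geometry of 16 is transferred suprafacially; and C3, with it C2, becomes cis to C4 and C1 because the titanium atom holding the dienol oxygen also binds the C10 carbonyl and so enforces the endo orientation. The absolute configuration comes from the TADDOLate ligand, which leaves one face of the bound dienol open. The step needs endo selectivity, retention of the Z dienophile and face selectivity: the first is secured by the chelate, the second by the expectation that 365 nm light holds the enedione photoequilibrium on the side of the more weakly absorbing Z isomer, the third by the ligand, while the constitutionally symmetrical dienophile removes any question of regiochemistry. Only C1 and C2 have to last, since C3 and C4 are flattened or lose their substituent in the next step.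

Step 12
Reactants: 18 all-cis (1S,2S,3S,4S) cycloadduct
Product: 20 [(1S,2S)-8-methoxy-1-[2-methoxy-3,4-bis(methoxymethoxy)phenyl]-6,7-bis(methoxymethoxy)-1,2-dihydronaphthalene-2,3-diyl]bis{[4-(methoxymethoxy)phenyl]methanone}, via C4 mesylate 19 (not isolated)
Conditions: MsCl, Et3N, CH2Cl2, −20 → 0 °C
Reagents that add atoms: none
Why: β-Elimination of a β-sulfonyloxy ketone (E1cB/E2 range); in the all-cis adduct H3 is anti to the C4 oxygen and C4a has no hydrogen, so the only possible alkene is C3=C4, conjugated with ring A and the C10 carbonyl. The benzylic C4, para to the C7 oxygen, also ionises easily, so triethylamine at low temperature should suffice and the C2 hydrogen, α to one ketone only, should stay in place; no stereocentre is formed and C1 and C2 are untouched.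

Step 13
Reactants: 20 hexakis(methoxymethyl) ether of the target
Product: 21 [(1S,2S)-1-(3,4-dihydroxy-2-methoxyphenyl)-6,7-dihydroxy-8-methoxy-1,2-dihydronaphthalene-2,3-diyl]bis[(4-hydroxyphenyl)methanone]
Conditions: HCl (2 M in MeOH), THF, rt → 40 °C, argon
Reagents that add atoms: none
Why: Acid-catalysed acetal exchange (methanolysis of aryl methoxymethyl ethers) frees all six phenols while the formaldehyde unit is carried off as its dimethyl acetal; aryl methyl ethers, ketones and the alkene are inert to dilute HCl near room temperature, and as no base is present C2 should keep its configuration.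

## Compound list

1 | 2,3,4-trihydroxybenzaldehyde | O=Cc1ccc(O)c(O)c1O | starting material
2 | 2-hydroxy-3,4-bis(methoxymethoxy)benzaldehyde | O=Cc1ccc(OCOC)c(OCOC)c1O | intermediate
3 | 2-methoxy-3,4-bis(methoxymethoxy)benzaldehyde | O=Cc1ccc(OCOC)c(OCOC)c1OC | intermediate
4 | [2-methoxy-3,4-bis(methoxymethoxy)phenyl]methanol | OCc1ccc(OCOC)c(OCOC)c1OC | intermediate
5 | [2-methoxy-3,4-bis(methoxymethoxy)phenyl]methyl methanesulfonate (not isolated) | CS(=O)(=O)OCc1ccc(OCOC)c(OCOC)c1OC | intermediate
6 | 1-(chloromethyl)-2-methoxy-3,4-bis(methoxymethoxy)benzene | ClCc1ccc(OCOC)c(OCOC)c1OC | intermediate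
7 | 2-methoxy-3,4-bis(methoxymethoxy)phenyl formate (not isolated) | O=COc1ccc(OCOC)c(OCOC)c1OC | intermediate
8 | 2-methoxy-3,4-bis(methoxymethoxy)phenol | Oc1ccc(OCOC)c(OCOC)c1OC | intermediate
9 | 2-hydroxy-3-methoxy-4,5-bis(methoxymethoxy)benzaldehyde | O=Cc1cc(OCOC)c(OCOC)c(OC)c1O | intermediate
10 | 6-formyl-2-methoxy-3,4-bis(methoxymethoxy)phenyl trifluoromethanesulfonate | O=Cc1cc(OCOC)c(OCOC)c(OC)c1OS(=O)(=O)C(F)(F)F | intermediate
11 | chloro{[2-methoxy-3,4-bis(methoxymethoxy)phenyl]methyl}zinc (not isolated) | Cl[Zn]Cc1ccc(OCOC)c(OCOC)c1OC | intermediate
12 | 3-methoxy-2-{[2-methoxy-3,4-bis(methoxymethoxy)phenyl]methyl}-4,5-bis(methoxymethoxy)benzaldehyde | O=Cc1cc(OCOC)c(OCOC)c(OC)c1Cc1ccc(OCOC)c(OCOC)c1OC | intermediate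
13 | 2,5-dibromofuran | Brc1ccc(Br)o1 | starting material
14 | [4-(methoxymethoxy)phenyl]boronic acid | COCOc1ccc(cc1)B(O)O | starting material
15 | 2,5-bis[4-(methoxymethoxy)phenyl]furan | COCOc1ccc(cc1)-c1ccc(o1)-c1ccc(OCOC)cc1 | intermediate
16 | (2Z)-1,4-bis[4-(methoxymethoxy)phenyl]but-2-ene-1,4-dione | COCOc1ccc(cc1)C(=O)/C=C\C(=O)c1ccc(OCOC)cc1 | intermediate
17 | photoenol of 12: cyclohexa-2,4-diene with an (E)-hydroxymethylidene group at C4a and a (Z)-arylmethylidene group at C8a, hydroxyl and aryl both outside (not isolated) | O\C=C1/C=C(OCOC)C(OCOC)=C(OC)/C1=C\c1ccc(OCOC)c(OCOC)c1OC | intermediate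
18 | [(1S,2S,3S,4S)-4-hydroxy-8-methoxy-1-[2-methoxy-3,4-bis(methoxymethoxy)phenyl]-6,7-bis(methoxymethoxy)-1,2,3,4-tetrahydronaphthalene-2,3-diyl]bis{[4-(methoxymethoxy)phenyl]methanone}, all-cis | COc1c([C@H]2c3c(cc(OCOC)c(OCOC)c3OC)[C@@H](O)[C@@H](C(=O)c3ccc(OCOC)cc3)[C@H]2C(=O)c2ccc(OCOC)cc2)ccc(OCOC)c1OCOC | intermediate
19 | C4 methanesulfonate of 18 (not isolated) | COc1c([C@H]2c3c(cc(OCOC)c(OCOC)c3OC)[C@@H](OS(C)(=O)=O)[C@@H](C(=O)c3ccc(OCOC)cc3)[C@H]2C(=O)c2ccc(OCOC)cc2)ccc(OCOC)c1OCOC | intermediate
20 | [(1S,2S)-8-methoxy-1-[2-methoxy-3,4-bis(methoxymethoxy)phenyl]-6,7-bis(methoxymethoxy)-1,2-dihydronaphthalene-2,3-diyl]bis{[4-(methoxymethoxy)phenyl]methanone} | COc1c([C@H]2c3c(cc(OCOC)c(OCOC)c3OC)C=C(C(=O)c3ccc(OCOC)cc3)[C@H]2C(=O)c2ccc(OCOC)cc2)ccc(OCOC)c1OCOC | intermediate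
21 | [(1S,2S)-1-(3,4-dihydroxy-2-methoxyphenyl)-6,7-dihydroxy-8-methoxy-1,2-dihydronaphthalene-2,3-diyl]bis[(4-hydroxyphenyl)methanone] | COc1c([C@H]2c3c(cc(O)c(O)c3OC)C=C(C(=O)c3ccc(O)cc3)[C@H]2C(=O)c2ccc(O)cc2)ccc(O)c1O | target

## Step count and risk

Total: 13 steps. Longest linear sequence: 9 steps (1, 2, 5, 6, 7, 8, 11, 12, 13). The ring C branch (steps 3, 4) and the enedione branch (steps 9, 10) join at steps 8 and 11.

**Step 11 (key step).**
- Most likely failure: insufficient facial selectivity, because the chiral titanium complex has to discriminate the faces of a dienol that carries a bulky outside aryl group beside the C8 methoxy group while many ether oxygens compete for the metal.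
- Further hazards: loss of dienophile geometry by nucleophile- or Lewis-acid-promoted Z-to-E isomerisation, which would feed the series with C1 and C2 trans; consumption of 16 by its own photochemistry; and slow capture when 16 absorbs much of the light.
- Fallback: resolution in place of asymmetric induction. Starting from 12 and 16, irradiation with Ti(Oi-Pr)4 alone should give the all-cis adduct as a racemate, 18 together with its enantiomer, the (1R,2R,3R,4R) adduct F1. Esterification of the C4 hydroxyl with (S)-2-methoxy-2-phenylacetic acid (DCC, DMAP) would give two diastereomers, the ester of 18, mandelate F2, and the ester of the enantiomer, mandelate F3, to be separated by chromatography or crystallisation. In F2 the carboxylate is a leaving group β to the C10 ketone; brief treatment with an amine base at low temperature should eliminate it and return to the route at 20, so this path replaces steps 11 and 12.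

**Step 12.**
- Most likely failure: loss of the C2 configuration by amine-mediated enolisation, or migration of the double bond into C2=C3 followed by oxidative aromatisation, since C2–H becomes allylic once C3=C4 is formed.
- Fallback: acid-mediated dehydration merged with unmasking. Starting from 18, HCl in methanol should ionise the benzylic C4 carbinol (the cation is stabilised by the para oxygen on C7), the cation should lose H3, and the same medium should cleave the six acetals. This leads directly to 21 without passing through 20 and makes no compound outside the list (entry F0).

**Step 8.**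
- Most likely failure: addition of the benzylic zinc reagent to the formyl group of 10, Wurtz-type homocoupling during zinc insertion into the electron-rich chloride, or slow coupling at the doubly ortho-substituted triflate.
- Fallback: a boron nucleophile instead of zinc. Starting from 6, palladium-catalysed borylation with bis(pinacolato)diboron and KOAc should give the benzylic boronate, pinacol ester F4. F4 is stable, can be purified and does not add to aldehydes. Suzuki–Miyaura coupling of F4 with 10 (PdCl2(dppf), K3PO4, dioxane/H2O) would return to the route at 12.

**Step 13.**
- Most likely failure: acid-induced epimerisation at C2 or double-bond migration during the time needed to cleave six ethers, and electrophilic capture of formaldehyde equivalents by the very electron-rich rings A and C.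
- Fallback: silyl transfer instead of protic solvolysis. Starting from 20, Me3SiOTf with 2,2'-bipyridyl in CH2Cl2 at 0 °C should convert the aryl acetals into aryl silyl ethers, the hexakis(trimethylsilyl) ether F5, with the methoxymethyl unit taken up by the pyridine base. Hydrolysis of F5 with water or methanol at neutral pH would give 21.

## Further compounds

F1 | step 11 | (1R,2R,3R,4R) enantiomer of 18, formed with 18 as the racemate | COc1c([C@@H]2c3c(cc(OCOC)c(OCOC)c3OC)[C@H](O)[C@H](C(=O)c3ccc(OCOC)cc3)[C@@H]2C(=O)c2ccc(OCOC)cc2)ccc(OCOC)c1OCOC
F2 | step 11 | (S)-2-methoxy-2-phenylacetate (C4 ester) of 18 | COc1c([C@H]2c3c(cc(OCOC)c(OCOC)c3OC)[C@@H](OC(=O)[C@@H](OC)c3ccccc3)[C@@H](C(=O)c3ccc(OCOC)cc3)[C@H]2C(=O)c2ccc(OCOC)cc2)ccc(OCOC)c1OCOC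
F3 | step 11 | (S)-2-methoxy-2-phenylacetate (C4 ester) of F1 | COc1c([C@@H]2c3c(cc(OCOC)c(OCOC)c3OC)[C@H](OC(=O)[C@@H](OC)c3ccccc3)[C@H](C(=O)c3ccc(OCOC)cc3)[C@@H]2C(=O)c2ccc(OCOC)cc2)ccc(OCOC)c1OCOC
F0 | step 12 | none | none
F4 | step 8 | 2-{[2-methoxy-3,4-bis(methoxymethoxy)phenyl]methyl}-4,4,5,5-tetramethyl-1,3,2-dioxaborolane | COc1c(CB2OC(C)(C)C(C)(C)O2)ccc(OCOC)c1OCOC
F5 | step 13 | hexakis(trimethylsilyl) ether of the target | COc1c([C@H]2c3c(cc(O[Si](C)(C)C)c(O[Si](C)(C)C)c3OC)C=C(C(=O)c3ccc(O[Si](C)(C)C)cc3)[C@H]2C(=O)c2ccc(O[Si](C)(C)C)cc2)ccc(O[Si](C)(C)C)c1O[Si](C)(C)C
A1 | alternative 1 | enediyne with methoxyethynyl and ring C on C1, aroyl on C2 and C3, ethynyl on C4 (methoxymethyl-protected) | COc1c([C@@H](C#COC)[C@H](C(=O)c2ccc(OCOC)cc2)/C(C(=O)c2ccc(OCOC)cc2)=C\C#C)ccc(OCOC)c1OCOC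
A2 | alternative 1 | 1,2-bis(4,4,5,5-tetramethyl-1,3,2-dioxaborolan-2-yl)ethyne | CC1(C)OB(OC1(C)C)C#CB1OC(C)(C)C(C)(C)O1
A3 | alternative 1 | 6,7-diboryl dihydronaphthalene with the target skeleton | COc1c([C@H]2c3c(cc(B4OC(C)(C)C(C)(C)O4)c(B4OC(C)(C)C(C)(C)O4)c3OC)C=C(C(=O)c3ccc(OCOC)cc3)[C@H]2C(=O)c2ccc(OCOC)cc2)ccc(OCOC)c1OCOC
A4 | alternative 2 | (dimethylamino)methylene ketone with a bis-aryl methine at C1 and two aroyl groups on C2 | CN(C)/C=C(/C(=O)c1ccc(OCOC)cc1)C(C(=O)c1ccc(OCOC)cc1)(C(=O)c1ccc(OCOC)cc1)C(c1ccc(OCOC)c(OCOC)c1OC)c1ccc(OCOC)c(OCOC)c1OC
A5 | alternative 2 | 1-aryl-2,2,3-triaroyl-1,2-dihydronaphthalene with the C1 configuration of the target | COc1c([C@H]2c3c(cc(OCOC)c(OCOC)c3OC)C=C(C(=O)c3ccc(OCOC)cc3)C2(C(=O)c2ccc(OCOC)cc2)C(=O)c2ccc(OCOC)cc2)ccc(OCOC)c1OCOC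
A6 | alternative 3 | racemic C1 carbinol with free ring C 4-hydroxyl and the enone-ketone chain on C4a | COc1c(C(O)c2c(/C=C(\CC(=O)c3ccc(OCOC)cc3)C(=O)c3ccc(OCOC)cc3)cc(OCOC)c(OCOC)c2OC)ccc(O)c1OCOC
A7 | alternative 3 | pentakis(methoxymethyl) ether of the target with free ring C 4-hydroxyl | COc1c([C@H]2c3c(cc(OCOC)c(OCOC)c3OC)C=C(C(=O)c3ccc(OCOC)cc3)[C@H]2C(=O)c2ccc(OCOC)cc2)ccc(O)c1OCOC
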